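# Proposed synthesis of CNP0330752.2 by an Ireland–Claisen relay of chirality from C7 to C4

Target: 2-[(3R,4S,6R)-4,6-dimethyl-6-[(2R,4E,6E)-2,4,6-trimethyl-8-phenylocta-4,6-dien-1-yl]-1,2-dioxan-3-yl]acetic acid. Carbons are numbered C1 (carboxyl) to C14 (benzylic CH2) throughout, also in the intermediates.

## Structural features

The molecule is a 1,2-dioxane whose ring carbons are C3 to C6, with the O–O bond bridging C3 and C6. C3 carries the C1–C2 acetic acid arm, C4 a methyl group, and the quaternary C6 a methyl group and the C7–C14 chain. The chain holds a methyl-bearing stereocentre at C8 and ends in a (10E,12E)-diene (methyls on C10 and C12) joined through C14 to phenyl.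

There are four stereocentres: C3 (R), C4 (S) and C6 (R) in the ring, and C8 (R) in the chain. C3 and C4 are adjacent and trans. C4 and C8 lie 1,5 to each other on either side of C6. In the chair the C3 arm, the C4 methyl and the C6 chain are all equatorial, which leaves the C6 methyl axial.

The fragile parts are the O–O bond and the diene. The O–O bond is sensitive to reducing agents, low-valent metals, carbon radicals and base, because C3–H is alpha to the peroxide and beta to the carboxyl. The diene, with its doubly activated C14 methylene, is sensitive to acid, oxidants and electrophilic metals.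

The real difficulty is twofold. C4 must be controlled relative to the remote C8 across a carbon that is itself a quaternary peroxide centre. Both C–O bonds of the peroxide must be made late and with defined configuration.

The key step exploits the C5–C6–C7 segment. Once C6=C7 is an alkene, this segment is an allyl unit flanked by the two methyl-bearing carbons. An oxygen on C7, next to C8, can be acylated and can pass its configuration to C4 through a six-membered pericyclic array. The (E)-C6=C7 alkene left behind is the olefin onto which a C3 hydroperoxide later closes the ring at C6.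

## Logic of the disconnections

36 is cut at the C11–C12 bond of the diene into 30 and 35. The diene would not survive electrophilic mercury or the peroxide-forming steps, so it is made last from two alkenyl partners of fixed geometry. This removes the benzyl-terminated C12–C14 piece and leaves 30 with all four stereocentres. The forward coupling must retain both alkene geometries and spare the O–O bond and the free acid.

35 is traced through 33 to 31 by exchanging the C–B bond for C–I and then removing H and I from the C12=C13 alkene. This reduces the side piece to a simple internal alkyne. The forward hydrometalation must be syn and must place the metal on the methyl-bearing carbon.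

30 is traced through 29 to 28 without cutting a skeletal bond. C1 is lowered to the alcohol level and masked as a silyl ether, because a carbonyl at C1 would make any leaving group on C3 eliminate. The forward deprotection and oxidation must be mild towards the O–O bond.

28 is opened at the C6–O bond to give 26. This reveals an open-chain hydroperoxide and the C6=C7 alkene, and removes the ring and the quaternary stereocentre in one move. The forward closure must be 6-exo and Markovnikov, must select the face of C6 that puts the chain equatorial, and the metal left on C7 must be removed without breaking O–O.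

26 is cut at the C3–O bond and traced through 25 and 24 to 23. The peroxide oxygen is introduced by displacement of a sulfonate of the epimeric alcohol, so the problem becomes a 1,3-diol with the 3,4-syn relation. The forward steps must tell the two hydroxyls apart and must give clean inversion without elimination.

23 is traced through 22 and cut at C2–C3 into 19 and 20. C1 and C2 come from 20, and C3 is set by the auxiliary in the same sense as the Felkin–Anh preference of 19. The forward aldol must not epimerise 19 at C4.

19 is traced through 18 to 17 by functional-group interchange at C3. Nothing is cut; the demand is a reduction that stops at the aldehyde.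

17 is cut at C4–C5 with re-formation of the C7–O bond, giving 14. This moves the alkene from C6=C7 to C5=C6, removes the C4 stereocentre and reduces the chain to a C5–C11 allylic ester. The forward rearrangement needs one ketene acetal geometry, a chair, and the 7R configuration.

14 is cut at the ester C–O bond into 12 and 13, and 12 is traced to 11 by removing the C7–H bond. C7 then needs no separate building block. The forward reduction must deliver hydride to the face that gives the 7,8-anti alcohol.

11 is cut at C6–C7 into 9 and 10. The isopropenyl unit (C5, C6 and its methyl) is split off. The forward addition must stop after one equivalent and must not enolise C8.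

9 is traced through 8 and 7 and cut at C8–C9 into 4 and 5. C8 is set by auxiliary-controlled alkylation with an electrophile that already carries the iodoalkene.

4 is traced through 3 to 1 by cutting the C10–CH3 and C11–I bonds. Both are made in one carbometalation of a terminal alkyne, which must be syn and must place methyl on the internal carbon.

## Other disconnections considered

Alternative 1: The cut is the C5–C6 single bond, between the ring methylene and the carbon that becomes the quaternary peroxide centre. In the forward sense the primary alkylzinc iodide A1 (C1–C5, with the C3 oxygen as a triethylsilyl ether and the C4 methyl in place) would be coupled with the (E)-2-iodoalkene A2 (C6–C9, carrying C8) under Pd(PPh3)4. The product is the open chain A3, which holds the same (E)-C6=C7 alkene that the chosen route reaches by rearrangement.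

- **For:** it is convergent. The alkene geometry is carried in from A2 and does not rest on a transition-state preference. On convergence and on certainty of the C6=C7 geometry it is the better plan.
- **Against:** C4 and C8 each need their own source of absolute configuration. The zinc reagent comes from a beta-branched iodide and must couple at a fully substituted alkenyl carbon. A2 needs its own regiocontrolled route. A3 ends at C9, so C10–C14 still need a separate C9–C10 bond construction.
- **Comparison:** both plans reach the same C3–C9 array and both must then invert C3 and close the peroxide, so the hardest steps are equal. A palladium cycle replaces a pericyclic shift, which trades enolate-geometry risk for transmetalation and beta-hydride risk. The coupling is shorter to the C3–C8 segment but should be longer overall because of the extra chain extension and the second chiral controller.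

Alternative 2: The cut is the C11–C12 bond of the diene with the peroxide ring complete. In the forward sense the vinyl iodide A4 (the methyl ester of 30) would be coupled with boronate 35 under PdCl2(dppf) and K3PO4 to give A5, the methyl ester of 36. This is the same bond, the same boron partner and the same mechanism as the last step of the chosen route; only the ester differs.

- **For:** the diene enters after every electrophilic and oxidative step. The ester keeps a carboxylate out of the coupling and should make A4 and A5 easier to purify. On that point it is the better variant.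
- **Against:** as a strategic step it sets no stereocentre and leaves open how the four stereocentres of A4 arise, so it must be paired with a step such as the relay used here. A5 needs a final saponification in which hydroxide meets a beta-peroxy ester, with a risk of elimination or O–O cleavage.
- **Comparison:** on structure and mechanism the two are equal, and the risk to the O–O bond from low-valent palladium is the same. The chosen end game should be one step shorter.

Alternative 3: The cut is the C6–CH3 bond. In the forward sense the cyclic methyl peroxyketal A6 would be ionised by Me3SiOTf, and Me3Al would transfer methyl to the C6 peroxycarbenium ion. The product is A7, the tert-butyldiphenylsilyl counterpart of 28.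

- **For:** C6 is set by axial attack on a ring cation whose C3, C4 and C6 substituents stay equatorial. This stereoelectronic preference should be more dependable than the facial selectivity of a mercury-induced closure. No mercury and no C7 radical are involved, and the ring closes by peroxyketal formation. On control of C6 and on avoiding radical demercuration it is the better plan.
- **Against:** it needs a C6 ketone, so the C6=C7 alkene and the C8-to-C4 relay are lost and C4 needs its own control. A C3 hydroperoxide is still required, with the same inversion problem. A strong Lewis acid and an alkylalane next to an O–O bond invite ring opening, Hock-type shifts or reduction. The methyl group costs a separate C–C bond-forming step on a late intermediate, whereas here it enters with 10.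
- **Comparison:** the step counts should be equal within a step or two. The chosen route is better in economy of chirality, the alternative in control of C6.

Key step: step 9

## Remarks and assumptions

- Compounds 5, 20 and 31 are taken as catalogue compounds; each is otherwise one routine step from one.
- C8 is set by auxiliary alkylation and not from the chiral pool. A pool entry from methyl 3-hydroxy-2-methylpropanoate in which the hydroxymethyl carbon becomes C7 would need the (S)-ester; the (R)-ester would lead to 8S by that sequence. It would also be about three steps longer.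
- The precursor of the key step is kept as the (3R,4R)-propanoate with the iodoalkene as spectator. Only its preparation is changed: the ketone is reached through a Weinreb amide, which avoids an epimerisable aldehyde and one redox step.
- The boronate needed for the diene has boron trans to the benzylic CH2. Its CIP descriptor is Z because carbon outranks boron.
- The sense of induction in step 12, (R)-auxiliary giving 3S, is assigned from the chelated chair model and has not been checked against a measured example here.

## Route

Step 1
Reactants: 1 prop-2-yn-1-ol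
Product: 3 (2E)-3-iodo-2-methylprop-2-en-1-ol, via alkenylalane 2 (not isolated)
Conditions: Me3Al (3 equiv), Cp2ZrCl2 (0.25 equiv), CH2Cl2, 0 °C to rt; then I2, THF, −30 to 0 °C; aq. K2CO3
Reagents that add atoms: trimethylaluminium, C[Al](C)C; iodine, II
Why: Zirconocene-catalysed carboalumination (Negishi) of the aluminium alkoxide adds methyl and aluminium syn across the alkyne with methyl on the internal carbon. Iodinolysis of the C–Al bond with retention gives the (E)-iodoalkene that becomes C10=C11.

Step 2
Reactants: 3 (2E)-3-iodo-2-methylprop-2-en-1-ol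
Product: 4 (1E)-3-bromo-1-iodo-2-methylprop-1-ene
Conditions: CBr4, PPh3, CH2Cl2, 0 °C
Reagents that add atoms: tetrabromomethane, BrC(Br)(Br)Br
Why: Appel bromination of the primary allylic alcohol is an SN2 displacement of an alkoxyphosphonium ion and should leave the iodoalkene and its geometry untouched.

Step 3
Reactants: 5 (4S)-4-benzyl-3-propanoyl-1,3-oxazolidin-2-one; 4 (1E)-3-bromo-1-iodo-2-methylprop-1-ene
Product: 7 (4S)-4-benzyl-3-[(2R,4E)-5-iodo-2,4-dimethylpent-4-enoyl]-1,3-oxazolidin-2-one, via sodium enolate 6 (not isolated)
Conditions: NaN(SiMe3)2, THF, −78 °C; then 4, −78 to −40 °C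
Reagents that add atoms: none
Why: Evans alkylation: the chelated (Z)-enolate 6 is attacked by the allylic bromide at its primary carbon on the face away from the benzyl group. This sets C8 as R (2R in the acyl chain).

Step 4
Reactants: 7 (4S)-4-benzyl-3-[(2R,4E)-5-iodo-2,4-dimethylpent-4-enoyl]-1,3-oxazolidin-2-one
Product: 8 (2R,4E)-5-iodo-2,4-dimethylpent-4-enoic acid
Conditions: LiOH, H2O2, THF/H2O, 0 °C; then Na2SO3; HCl to pH 2
Reagents that add atoms: hydrogen peroxide, OO
Why: Hydroperoxide anion attacks the exocyclic imide carbonyl selectively, so the auxiliary is released without ring opening and without epimerising C8. Sulfite reduces the peracid first formed.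

Step 5
Reactants: 8 (2R,4E)-5-iodo-2,4-dimethylpent-4-enoic acid
Product: 9 (2R,4E)-5-iodo-N-methoxy-N,2,4-trimethylpent-4-enamide
Conditions: MeNH(OMe)·HCl, 1-ethyl-3-(3-dimethylaminopropyl)carbodiimide hydrochloride, 1-hydroxybenzotriazole, iPr2NEt, CH2Cl2, 0 °C to rt
Reagents that add atoms: N,O-dimethylhydroxylamine hydrochloride, CNOC.Cl
Why: Carbodiimide-mediated amide formation through the benzotriazolyl ester; the stereocentre of a simple alpha-methyl acid should survive.

Step 6
Reactants: 9 (2R,4E)-5-iodo-N-methoxy-N,2,4-trimethylpent-4-enamide; 10 prop-1-en-2-ylmagnesium bromide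
Product: 11 (4R,6E)-7-iodo-2,4,6-trimethylhepta-1,6-dien-3-one
Conditions: THF, 0 °C; cold 1 M HCl
Reagents that add atoms: none
Why: Weinreb ketone synthesis: the magnesium-chelated tetrahedral adduct persists until the acidic quench, which prevents a second addition and keeps C8 from enolising. The Grignard reagent should not exchange with the iodoalkene at 0 °C.

Step 7
Reactants: 11 (4R,6E)-7-iodo-2,4,6-trimethylhepta-1,6-dien-3-one
Product: 12 (3R,4R,6E)-7-iodo-2,4,6-trimethylhepta-1,6-dien-3-ol
Conditions: 2-methyl-CBS-oxazaborolidine (0.2 equiv, enantiomer chosen for the C7 configuration of 12), catecholborane, toluene, −78 °C; MeOH, aq. NaOH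
Reagents that add atoms: none
Why: Corey–Bakshi–Shibata reduction: the ketone binds the oxazaborolidine anti to the conjugated isopropenyl group, which acts as the large substituent, and hydride is delivered to the face that gives 7R (3R in the name). Felkin–Anh control by C8 prefers the same 7,8-anti alcohol, so catalyst and substrate are matched; catecholborane at −78 °C should leave the alkenes alone.

Step 8
Reactants: 12 (3R,4R,6E)-7-iodo-2,4,6-trimethylhepta-1,6-dien-3-ol; 13 propanoyl chloride
Product: 14 (3R,4R,6E)-7-iodo-2,4,6-trimethylhepta-1,6-dien-3-yl propanoate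
Conditions: pyridine, 4-(dimethylamino)pyridine (cat.), CH2Cl2, 0 °C
Reagents that add atoms: none
Why: Nucleophile-catalysed O-acylation of the secondary allylic alcohol; no stereocentre is touched.

Step 9
Reactants: 14 (3R,4R,6E)-7-iodo-2,4,6-trimethylhepta-1,6-dien-3-yl propanoate
Product: 17 (2S,4E,6R,8E)-9-iodo-2,4,6,8-tetramethylnona-4,8-dienoic acid, via silyl ketene acetal 15 (not isolated), via trimethylsilyl ester 16 (not isolated)
Conditions: LiN(iPr)2 (1.15 equiv), THF, −78 °C; Me3SiCl/Et3N, −78 °C to rt, then 45 °C; 1 M HCl
Reagents that add atoms: none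
Why: Kinetic deprotonation of 14 by the amide base in THF without a polar cosolvent goes through a closed transition state and gives the enolate with methyl cis to the allylic oxygen, which O-silylation fixes as the (E)-silyl ketene acetal 15. On warming, 15 undergoes a concerted suprafacial [3,3]-sigmatropic shift through a chair: the C7–O bond breaks while C4 bonds to C5, and the silyl ester 16 is hydrolysed on work-up. The closest known reaction type is the Ireland–Claisen rearrangement of propanoates of secondary 2-methylallylic alcohols. No ring is closed. The new stereocentre C4 is controlled by the 7R carbinol configuration acting through the chair together with the ketene acetal geometry: with the C8 residue equatorial on C7 and the ketene acetal methyl pseudo-axial, C5 is bonded on the face that gives 4S, and the C7 stereocentre is traded for the (6E) alkene. The step needs high E selectivity in enolisation, chair over boat, and the equatorial C8 residue. These are secured by THF alone at −78 °C with immediate silyl trapping, by the normal preference of acyclic allyl ketene acetals, and by the strain an axial C8 group would meet against the C5 hydrogen and the silyloxy group. Ester deprotonation should be much faster than metalation of the iodoalkene C–H with only a slight excess of base.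

Step 10
Reactants: 17 (2S,4E,6R,8E)-9-iodo-2,4,6,8-tetramethylnona-4,8-dienoic acid
Product: 18 (2S,4E,6R,8E)-9-iodo-N-methoxy-N,2,4,6,8-pentamethylnona-4,8-dienamide
Conditions: MeNH(OMe)·HCl, 1-ethyl-3-(3-dimethylaminopropyl)carbodiimide hydrochloride, 1-hydroxybenzotriazole, iPr2NEt, CH2Cl2, 0 °C to rt
Reagents that add atoms: N,O-dimethylhydroxylamine hydrochloride, CNOC.Cl
Why: The same carbodiimide amidation as in step 5; it prepares C3 for a reduction that stops at the aldehyde.

Step 11
Reactants: 18 (2S,4E,6R,8E)-9-iodo-N-methoxy-N,2,4,6,8-pentamethylnona-4,8-dienamide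
Product: 19 (2S,4E,6R,8E)-9-iodo-2,4,6,8-tetramethylnona-4,8-dienal
Conditions: iBu2AlH, THF, −78 °C; aq. potassium sodium tartrate
Reagents that add atoms: none
Why: Hydride addition to the Weinreb amide gives a stable aluminium chelate that releases the aldehyde only on work-up, so over-reduction and epimerisation at C4 are avoided. The aldehyde is used at once.

Step 12
Reactants: 19 (2S,4E,6R,8E)-9-iodo-2,4,6,8-tetramethylnona-4,8-dienal; 20 1-[(4R)-4-benzyl-2-sulfanylidene-1,3-thiazolidin-3-yl]ethan-1-one
Product: 22 (3S,4S,6E,8R,10E)-1-[(4R)-4-benzyl-2-sulfanylidene-1,3-thiazolidin-3-yl]-3-hydroxy-11-iodo-4,6,8,10-tetramethylundeca-6,10-dien-1-one, via titanium enolate 21 (not isolated)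
Conditions: 20, TiCl4, iPr2NEt, CH2Cl2, −78 to −40 °C; then 19, −78 °C; aq. NH4Cl
Reagents that add atoms: none
Why: Thiazolidinethione acetate aldol through a chelated Zimmerman–Traxler chair: enolate 21 adds to the aldehyde on the face away from the auxiliary benzyl group, which gives 3S. The Felkin–Anh preference of the C4-branched aldehyde is for the same 3,4-syn product, so the pair is matched.

Step 13
Reactants: 22 (3S,4S,6E,8R,10E)-1-[(4R)-4-benzyl-2-sulfanylidene-1,3-thiazolidin-3-yl]-3-hydroxy-11-iodo-4,6,8,10-tetramethylundeca-6,10-dien-1-one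
Product: 23 (3S,4S,6E,8R,10E)-11-iodo-4,6,8,10-tetramethylundeca-6,10-diene-1,3-diol
Conditions: NaBH4, THF/EtOH, 0 °C
Reagents that add atoms: none
Why: The activated N-acyl thiazolidinethione is reduced by borohydride to the primary alcohol with release of the auxiliary. C1 is thereby taken to the alcohol level, which later keeps the C3 leaving group from beta-elimination.

Step 14
Reactants: 23 (3S,4S,6E,8R,10E)-11-iodo-4,6,8,10-tetramethylundeca-6,10-diene-1,3-diol
Product: 24 (3S,4S,6E,8R,10E)-11-iodo-4,6,8,10-tetramethyl-1-{[tri(propan-2-yl)silyl]oxy}undeca-6,10-dien-3-ol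
Conditions: iPr3SiCl, imidazole, CH2Cl2, 0 °C
Reagents that add atoms: chlorotri(propan-2-yl)silane, CC(C)[Si](Cl)(C(C)C)C(C)C
Why: The bulky silyl chloride should react with the primary hydroxyl much faster than with the hindered secondary one. The triisopropylsilyl ether resists the alkaline peroxide of step 16 and the acid of step 17.

Step 15
Reactants: 24 (3S,4S,6E,8R,10E)-11-iodo-4,6,8,10-tetramethyl-1-{[tri(propan-2-yl)silyl]oxy}undeca-6,10-dien-3-ol
Product: 25 (3S,4S,6E,8R,10E)-11-iodo-4,6,8,10-tetramethyl-1-{[tri(propan-2-yl)silyl]oxy}undeca-6,10-dien-3-yl methanesulfonate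
Conditions: MeSO2Cl, Et3N, CH2Cl2, −10 °C
Reagents that add atoms: methanesulfonyl chloride, CS(=O)(=O)Cl
Why: O-sulfonylation with retention at C3 turns the hydroxyl into a leaving group for the SN2 step.

Step 16
Reactants: 25 (3S,4S,6E,8R,10E)-11-iodo-4,6,8,10-tetramethyl-1-{[tri(propan-2-yl)silyl]oxy}undeca-6,10-dien-3-yl methanesulfonate
Product: 26 {[(3R,4S,6E,8R,10E)-3-hydroperoxy-11-iodo-4,6,8,10-tetramethylundeca-6,10-dien-1-yl]oxy}tri(propan-2-yl)silane
Conditions: H2O2 (50% aq., large excess), KOH, MeOH/THF, 0 °C to rt
Reagents that add atoms: hydrogen peroxide, OO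
Why: SN2 displacement of a secondary sulfonate by hydroperoxide anion, a weakly basic alpha-effect nucleophile, with inversion gives 3R. The large excess of H2O2 suppresses a second alkylation, and with C1 at the alcohol level no acidified C2–H promotes elimination.

Step 17
Reactants: 26 {[(3R,4S,6E,8R,10E)-3-hydroperoxy-11-iodo-4,6,8,10-tetramethylundeca-6,10-dien-1-yl]oxy}tri(propan-2-yl)silane
Product: 28 {2-[(3R,4S,6R)-6-[(2R,4E)-5-iodo-2,4-dimethylpent-4-en-1-yl]-4,6-dimethyl-1,2-dioxan-3-yl]ethoxy}tri(propan-2-yl)silane, via C7-acetoxymercurio dioxane 27 (not isolated)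
Conditions: Hg(OAc)2, HClO4 (cat.), CH2Cl2, rt; then NaBH4, 2 M NaOH, 0 °C
Reagents that add atoms: none
Why: Cycloperoxymercuration: divalent mercury activates the electron-richer C6=C7 alkene, and the hydroperoxide oxygen adds to the more substituted C6 in 6-exo mode, anti to mercury. In the chair the C3 and C4 substituents and the mercury-bearing C7 are equatorial and the C6 methyl axial, which gives 6S in 27; the acid makes the addition reversible so that this most stable isomer should prevail. Alkaline borohydride then replaces mercury on C7 by hydrogen.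

Step 18
Reactants: 28 {2-[(3R,4S,6R)-6-[(2R,4E)-5-iodo-2,4-dimethylpent-4-en-1-yl]-4,6-dimethyl-1,2-dioxan-3-yl]ethoxy}tri(propan-2-yl)silane
Product: 29 2-[(3R,4S,6R)-6-[(2R,4E)-5-iodo-2,4-dimethylpent-4-en-1-yl]-4,6-dimethyl-1,2-dioxan-3-yl]ethan-1-ol
Conditions: Bu4NF, AcOH (1:1), THF, 0 °C to rt
Reagents that add atoms: none
Why: Fluoride cleaves the Si–O bond. The acetic acid buffer keeps the medium from becoming basic enough to remove the C3 hydrogen and start a Kornblum–DeLaMare cleavage of the peroxide.

Step 19
Reactants: 29 2-[(3R,4S,6R)-6-[(2R,4E)-5-iodo-2,4-dimethylpent-4-en-1-yl]-4,6-dimethyl-1,2-dioxan-3-yl]ethan-1-ol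
Product: 30 2-[(3R,4S,6R)-6-[(2R,4E)-5-iodo-2,4-dimethylpent-4-en-1-yl]-4,6-dimethyl-1,2-dioxan-3-yl]acetic acid
Conditions: 2,2,6,6-tetramethylpiperidin-1-oxyl (0.2 equiv), PhI(OAc)2 (2.2 equiv), MeCN/H2O (1:1), rt
Reagents that add atoms: water, O
Why: Oxoammonium-mediated oxidation takes the primary alcohol through the aldehyde hydrate to the acid. It uses no reducing metal and no strong base, so the O–O bond and the iodoalkene should survive.

Step 20
Reactants: 31 but-2-yn-1-ylbenzene
Product: 33 [(2E)-3-iodobut-2-en-1-yl]benzene, via alkenylzirconocene 32 (not isolated)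
Conditions: Cp2Zr(H)Cl (1.5 equiv), THF, 50 °C; then I2, 0 °C
Reagents that add atoms: iodine, II
Why: Hydrozirconation is a syn addition, and under equilibrating conditions (excess hydride, gentle heat) zirconium settles on the less hindered, methyl-bearing carbon. Iodinolysis with retention gives the (E)-iodide, and any minor regioisomer is removed at this stage.

Step 21
Reactants: 33 [(2E)-3-iodobut-2-en-1-yl]benzene
Product: 35 4,4,5,5-tetramethyl-2-[(2Z)-4-phenylbut-2-en-2-yl]-1,3,2-dioxaborolane, via alkenyllithium 34 (not isolated)
Conditions: tBuLi (2.1 equiv), Et2O, −78 °C; then 2-isopropoxy-4,4,5,5-tetramethyl-1,3,2-dioxaborolane, −78 °C to rt; HCl in Et2O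
Reagents that add atoms: 2-isopropoxy-4,4,5,5-tetramethyl-1,3,2-dioxaborolane, CC(C)OB1OC(C)(C)C(C)(C)O1
Why: Iodine–lithium exchange on an alkenyl iodide and capture of the alkenyllithium by the borate both go with retention, so boron ends up trans to the benzylic CH2.

Step 22
Reactants: 30 2-[(3R,4S,6R)-6-[(2R,4E)-5-iodo-2,4-dimethylpent-4-en-1-yl]-4,6-dimethyl-1,2-dioxan-3-yl]acetic acid; 35 4,4,5,5-tetramethyl-2-[(2Z)-4-phenylbut-2-en-2-yl]-1,3,2-dioxaborolane
Product: 36 2-[(3R,4S,6R)-4,6-dimethyl-6-[(2R,4E,6E)-2,4,6-trimethyl-8-phenylocta-4,6-dien-1-yl]-1,2-dioxan-3-yl]acetic acid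
Conditions: PdCl2(dppf) (5 mol%), K3PO4 (3 equiv), degassed THF/H2O, rt; then pH 4 buffer
Reagents that add atoms: none
Why: Suzuki–Miyaura coupling: oxidative addition into the C11–I bond and transmetalation from the boronate both go with retention, so the (10E,12E) diene follows from the two partners. Room temperature and aqueous phosphate are chosen to spare the dialkyl peroxide and the beta-peroxy carboxylate.

## Compound list

1 | prop-2-yn-1-ol | C#CCO | starting material
2 | dimethyl[(1E)-3-[(dimethylalumanyl)oxy]-2-methylprop-1-en-1-yl]alumane | C[Al](C)/C=C(\C)CO[Al](C)C | intermediate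
3 | (2E)-3-iodo-2-methylprop-2-en-1-ol | OC/C(C)=C/I | intermediate
4 | (1E)-3-bromo-1-iodo-2-methylprop-1-ene | BrC/C(C)=C/I | intermediate
5 | (4S)-4-benzyl-3-propanoyl-1,3-oxazolidin-2-one | CCC(=O)N1[C@@H](Cc2ccccc2)COC1=O | starting material
6 | sodium (1Z)-1-[(4S)-4-benzyl-2-oxo-1,3-oxazolidin-3-yl]prop-1-en-1-olate | C/C=C(\O[Na])N1[C@@H](Cc2ccccc2)COC1=O | intermediate
7 | (4S)-4-benzyl-3-[(2R,4E)-5-iodo-2,4-dimethylpent-4-enoyl]-1,3-oxazolidin-2-one | I/C=C(\C)C[C@@H](C)C(=O)N1[C@@H](Cc2ccccc2)COC1=O | intermediate
8 | (2R,4E)-5-iodo-2,4-dimethylpent-4-enoic acid | I/C=C(\C)C[C@@H](C)C(=O)O | intermediate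
9 | (2R,4E)-5-iodo-N-methoxy-N,2,4-trimethylpent-4-enamide | I/C=C(\C)C[C@@H](C)C(=O)N(C)OC | intermediate
10 | prop-1-en-2-ylmagnesium bromide | C=C(C)[Mg]Br | starting material
11 | (4R,6E)-7-iodo-2,4,6-trimethylhepta-1,6-dien-3-one | I/C=C(\C)C[C@@H](C)C(=O)C(C)=C | intermediate
12 | (3R,4R,6E)-7-iodo-2,4,6-trimethylhepta-1,6-dien-3-ol | I/C=C(\C)C[C@@H](C)[C@@H](O)C(C)=C | intermediate
13 | propanoyl chloride | CCC(=O)Cl | starting material
14 | (3R,4R,6E)-7-iodo-2,4,6-trimethylhepta-1,6-dien-3-yl propanoate | I/C=C(\C)C[C@@H](C)[C@@H](OC(=O)CC)C(C)=C | intermediate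
15 | trimethyl{[(1E)-1-{[(3R,4R,6E)-7-iodo-2,4,6-trimethylhepta-1,6-dien-3-yl]oxy}prop-1-en-1-yl]oxy}silane | I/C=C(\C)C[C@@H](C)[C@@H](O/C(O[Si](C)(C)C)=C\C)C(C)=C | intermediate
16 | trimethylsilyl (2S,4E,6R,8E)-9-iodo-2,4,6,8-tetramethylnona-4,8-dienoate | I/C=C(\C)C[C@@H](C)/C=C(\C)C[C@H](C)C(=O)O[Si](C)(C)C | intermediate
17 | (2S,4E,6R,8E)-9-iodo-2,4,6,8-tetramethylnona-4,8-dienoic acid | I/C=C(\C)C[C@@H](C)/C=C(\C)C[C@H](C)C(=O)O | intermediate
18 | (2S,4E,6R,8E)-9-iodo-N-methoxy-N,2,4,6,8-pentamethylnona-4,8-dienamide | I/C=C(\C)C[C@@H](C)/C=C(\C)C[C@H](C)C(=O)N(C)OC | intermediate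
19 | (2S,4E,6R,8E)-9-iodo-2,4,6,8-tetramethylnona-4,8-dienal | I/C=C(\C)C[C@@H](C)/C=C(\C)C[C@H](C)C=O | intermediate
20 | 1-[(4R)-4-benzyl-2-sulfanylidene-1,3-thiazolidin-3-yl]ethan-1-one | CC(=O)N1[C@H](Cc2ccccc2)CSC1=S | starting material
21 | trichloro({1-[(4R)-4-benzyl-2-sulfanylidene-1,3-thiazolidin-3-yl]ethenyl}oxy)titanium | C=C(O[Ti](Cl)(Cl)Cl)N1[C@H](Cc2ccccc2)CSC1=S | intermediate
22 | (3S,4S,6E,8R,10E)-1-[(4R)-4-benzyl-2-sulfanylidene-1,3-thiazolidin-3-yl]-3-hydroxy-11-iodo-4,6,8,10-tetramethylundeca-6,10-dien-1-one | I/C=C(\C)C[C@@H](C)/C=C(\C)C[C@H](C)[C@@H](O)CC(=O)N1[C@H](Cc2ccccc2)CSC1=S | intermediate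
23 | (3S,4S,6E,8R,10E)-11-iodo-4,6,8,10-tetramethylundeca-6,10-diene-1,3-diol | I/C=C(\C)C[C@@H](C)/C=C(\C)C[C@H](C)[C@@H](O)CCO | intermediate
24 | (3S,4S,6E,8R,10E)-11-iodo-4,6,8,10-tetramethyl-1-{[tri(propan-2-yl)silyl]oxy}undeca-6,10-dien-3-ol | I/C=C(\C)C[C@@H](C)/C=C(\C)C[C@H](C)[C@@H](O)CCO[Si](C(C)C)(C(C)C)C(C)C | intermediate
25 | (3S,4S,6E,8R,10E)-11-iodo-4,6,8,10-tetramethyl-1-{[tri(propan-2-yl)silyl]oxy}undeca-6,10-dien-3-yl methanesulfonate | I/C=C(\C)C[C@@H](C)/C=C(\C)C[C@H](C)[C@@H](OS(C)(=O)=O)CCO[Si](C(C)C)(C(C)C)C(C)C | intermediate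
26 | {[(3R,4S,6E,8R,10E)-3-hydroperoxy-11-iodo-4,6,8,10-tetramethylundeca-6,10-dien-1-yl]oxy}tri(propan-2-yl)silane | I/C=C(\C)C[C@@H](C)/C=C(\C)C[C@H](C)[C@H](OO)CCO[Si](C(C)C)(C(C)C)C(C)C | intermediate
27 | compound 28 bearing an acetoxymercurio group on C7 (anti to the new C6–O bond; 7R) | I/C=C(\C)C[C@@H](C)[C@@H]([Hg]OC(C)=O)[C@]1(C)C[C@H](C)[C@@H](CCO[Si](C(C)C)(C(C)C)C(C)C)OO1 | intermediate
28 | {2-[(3R,4S,6R)-6-[(2R,4E)-5-iodo-2,4-dimethylpent-4-en-1-yl]-4,6-dimethyl-1,2-dioxan-3-yl]ethoxy}tri(propan-2-yl)silane | I/C=C(\C)C[C@@H](C)C[C@]1(C)C[C@H](C)[C@@H](CCO[Si](C(C)C)(C(C)C)C(C)C)OO1 | intermediate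
29 | 2-[(3R,4S,6R)-6-[(2R,4E)-5-iodo-2,4-dimethylpent-4-en-1-yl]-4,6-dimethyl-1,2-dioxan-3-yl]ethan-1-ol | I/C=C(\C)C[C@@H](C)C[C@]1(C)C[C@H](C)[C@@H](CCO)OO1 | intermediate
30 | 2-[(3R,4S,6R)-6-[(2R,4E)-5-iodo-2,4-dimethylpent-4-en-1-yl]-4,6-dimethyl-1,2-dioxan-3-yl]acetic acid | I/C=C(\C)C[C@@H](C)C[C@]1(C)C[C@H](C)[C@@H](CC(=O)O)OO1 | intermediate
31 | but-2-yn-1-ylbenzene | CC#CCc1ccccc1 | starting material
32 | chlorobis(cyclopentadienyl)[(2E)-4-phenylbut-2-en-2-yl]zirconium | C/C(=C\Cc1ccccc1)[Zr](Cl)(C1C=CC=C1)C1C=CC=C1 | intermediate
33 | [(2E)-3-iodobut-2-en-1-yl]benzene | C/C(I)=C\Cc1ccccc1 | intermediate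
34 | [(2Z)-4-phenylbut-2-en-2-yl]lithium (lithium trans to the benzylic CH2) | C/C([Li])=C\Cc1ccccc1 | intermediate
35 | 4,4,5,5-tetramethyl-2-[(2Z)-4-phenylbut-2-en-2-yl]-1,3,2-dioxaborolane | C/C(B1OC(C)(C)C(C)(C)O1)=C\Cc1ccccc1 | intermediate
36 | 2-[(3R,4S,6R)-4,6-dimethyl-6-[(2R,4E,6E)-2,4,6-trimethyl-8-phenylocta-4,6-dien-1-yl]-1,2-dioxan-3-yl]acetic acid | CC(=C\Cc1ccccc1)/C=C(\C)C[C@@H](C)C[C@]1(C)C[C@H](C)[C@@H](CC(=O)O)OO1 | target

## Step count and least certain steps

Total: 22 steps. Longest linear sequence: 20 steps (steps 1 to 19, then step 22). Steps 20 and 21 form the side branch to 35.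

**Step 9 (key step).** What may go wrong is erosion of the ketene acetal geometry during enolisation, which would pass directly into loss of configuration at C4. Competing metalation of the iodoalkene C–H by the amide base is a second risk. Fallback: the C4–C5 bond is made by auxiliary alkylation instead of by rearrangement, setting out from 9 and returning at 17. Reduction of 9 with iBu2AlH at −78 °C would give (2R,4E)-5-iodo-2,4-dimethylpent-4-enal F1. Wittig olefination with ethyl 2-(triphenylphosphoranylidene)propanoate would give ethyl (2E,4R,6E)-7-iodo-2,4,6-trimethylhepta-2,6-dienoate F2. Reduction with iBu2AlH would give (2E,4R,6E)-7-iodo-2,4,6-trimethylhepta-2,6-dien-1-ol F3, and CBr4/PPh3 would give (1E,4R,5E)-7-bromo-1-iodo-2,4,6-trimethylhepta-1,5-diene F4. Alkylation of the sodium enolate of (4R)-4-benzyl-3-propanoyl-1,3-oxazolidin-2-one with F4 would give (4R)-4-benzyl-3-[(2S,4E,6R,8E)-9-iodo-2,4,6,8-tetramethylnona-4,8-dienoyl]-1,3-oxazolidin-2-one F5. Cleavage with LiOH/H2O2 returns 17.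

**Step 16.** What may go wrong is elimination of methanesulfonic acid outrunning substitution at the hindered, beta-branched secondary carbon. Further alkylation or base-induced decomposition of the hydroperoxide once formed is a second risk. Fallback: a mono-protected peroxide anion is alkylated in a dipolar aprotic medium and then unmasked, setting out from 25 and returning at 26. With 2-hydroperoxy-2-methoxypropane (made by ozonolysis of 2,3-dimethylbut-2-ene in methanol) and CsOH in DMF at 0 °C, 25 would give the peroxyketal {[(3R,4S,6E,8R,10E)-11-iodo-3-[(2-methoxypropan-2-yl)peroxy]-4,6,8,10-tetramethylundeca-6,10-dien-1-yl]oxy}tri(propan-2-yl)silane F6. Mild hydrolysis with AcOH/THF/H2O releases 26.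

**Step 17.** What may go wrong is insufficient facial selectivity at C6 in the ring closure. During hydride demercuration the C7 radical may also fragment with cleavage of the O–O bond to give an epoxide. Fallback: an ionic closure without mercury or a carbon radical, setting out from 26 and returning at 28. A catalytic strong Brønsted acid (CF3SO3H, CH2Cl2, −40 °C) would protonate C6=C7 in the Markovnikov sense, and the C3 hydroperoxide would capture the tertiary C6 cation. This is the intramolecular form of the classical acid-catalysed addition of a hydroperoxide to an alkene. Reversible ionisation at C6 should let the ring settle with the chain equatorial. No new compound is involved.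

**Step 7.** What may go wrong is poor discrimination by the oxazaborolidine between the isopropenyl group and the branched alkyl residue, giving a mixture at C7.

**Step 22.** What may go wrong is cleavage of the O–O bond by zerovalent palladium or phosphine, or protodeboronation of the hindered alkenyl boronate before it transmetalates. Fallback: a palladium-free, copper-mediated coupling of a stannane, setting out from 33 and returning at 36. Exchange of 33 with tBuLi and capture with Bu3SnCl would give tributyl[(2E)-4-phenylbut-2-en-2-yl]stannane F7. Treatment of F7 and 30 with copper thiophene-2-carboxylate, Cu(O2CC4H3S), in N-methylpyrrolidin-2-one at 0 °C would give 36 under neutral, phosphine-free conditions.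

## Further compounds

F1 | step 9 | (2R,4E)-5-iodo-2,4-dimethylpent-4-enal | I/C=C(\C)C[C@@H](C)C=O
F2 | step 9 | ethyl (2E,4R,6E)-7-iodo-2,4,6-trimethylhepta-2,6-dienoate | I/C=C(\C)C[C@@H](C)/C=C(\C)C(=O)OCC
F3 | step 9 | (2E,4R,6E)-7-iodo-2,4,6-trimethylhepta-2,6-dien-1-ol | I/C=C(\C)C[C@@H](C)/C=C(\C)CO
F4 | step 9 | (1E,4R,5E)-7-bromo-1-iodo-2,4,6-trimethylhepta-1,5-diene | I/C=C(\C)C[C@@H](C)/C=C(\C)CBr
F5 | step 9 | (4R)-4-benzyl-3-[(2S,4E,6R,8E)-9-iodo-2,4,6,8-tetramethylnona-4,8-dienoyl]-1,3-oxazolidin-2-one | I/C=C(\C)C[C@@H](C)/C=C(\C)C[C@H](C)C(=O)N1[C@H](Cc2ccccc2)COC1=O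
F6 | step 16 | {[(3R,4S,6E,8R,10E)-11-iodo-3-[(2-methoxypropan-2-yl)peroxy]-4,6,8,10-tetramethylundeca-6,10-dien-1-yl]oxy}tri(propan-2-yl)silane | I/C=C(\C)C[C@@H](C)/C=C(\C)C[C@H](C)[C@H](OOC(C)(C)OC)CCO[Si](C(C)C)(C(C)C)C(C)C
F0 | step 17 | none | none
F7 | step 22 | tributyl[(2E)-4-phenylbut-2-en-2-yl]stannane | C/C(=C\Cc1ccccc1)[Sn](CCCC)(CCCC)CCCC
A1 | alternative 1 | primary alkylzinc iodide C1–C5: iodo{(2R,3S)-5-[(tert-butyldiphenylsilyl)oxy]-2-methyl-3-[(triethylsilyl)oxy]pentyl}zinc | I[Zn]C[C@H](C)[C@H](CCO[Si](c1ccccc1)(c1ccccc1)C(C)(C)C)O[Si](CC)(CC)CC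
A2 | alternative 1 | (E)-2-iodoalkene C6–C9: 1-({[(2S,3E)-4-iodo-2-methylpent-3-en-1-yl]oxy}methyl)-4-methoxybenzene | COc1ccc(COC[C@@H](C)/C=C(\C)I)cc1
A3 | alternative 1 | protected C1–C9 chain with the (E)-C6=C7 alkene (C9 4-methoxybenzyl ether, C3 triethylsilyl ether, C1 tert-butyldiphenylsilyl ether) | COc1ccc(COC[C@@H](C)/C=C(\C)C[C@H](C)[C@H](CCO[Si](c2ccccc2)(c2ccccc2)C(C)(C)C)O[Si](CC)(CC)CC)cc1
A4 | alternative 2 | methyl 2-[(3R,4S,6R)-6-[(2R,4E)-5-iodo-2,4-dimethylpent-4-en-1-yl]-4,6-dimethyl-1,2-dioxan-3-yl]acetate | I/C=C(\C)C[C@@H](C)C[C@]1(C)C[C@H](C)[C@@H](CC(=O)OC)OO1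
A5 | alternative 2 | methyl 2-[(3R,4S,6R)-4,6-dimethyl-6-[(2R,4E,6E)-2,4,6-trimethyl-8-phenylocta-4,6-dien-1-yl]-1,2-dioxan-3-yl]acetate | CC(=C\Cc1ccccc1)/C=C(\C)C[C@@H](C)C[C@]1(C)C[C@H](C)[C@@H](CC(=O)OC)OO1
A6 | alternative 3 | cyclic methyl peroxyketal: tert-butyl{2-[(3R,4S)-6-[(2R,4E)-5-iodo-2,4-dimethylpent-4-en-1-yl]-6-methoxy-4-methyl-1,2-dioxan-3-yl]ethoxy}diphenylsilane (C6 either configuration) | I/C=C(\C)C[C@@H](C)CC1(OC)C[C@H](C)[C@@H](CCO[Si](c2ccccc2)(c2ccccc2)C(C)(C)C)OO1
A7 | alternative 3 | tert-butyl{2-[(3R,4S,6R)-6-[(2R,4E)-5-iodo-2,4-dimethylpent-4-en-1-yl]-4,6-dimethyl-1,2-dioxan-3-yl]ethoxy}diphenylsilane | I/C=C(\C)C[C@@H](C)C[C@]1(C)C[C@H](C)[C@@H](CCO[Si](c2ccccc2)(c2ccccc2)C(C)(C)C)OO1
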